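## Analysis of the target

Numbering used here: the eight-membered ring is C1, C2, C3, C4, C6, C7, C8, C9, and C5 is the cyclopropane CH2 bridging C4 and C6. C1 carries the side-chain methine C10, which bears C11H2OAc and the homoprenyl tail C12–C13–C14=C15. C2 carries the lactone CH2 (C18), C3 the lactone carbonyl (C19), C7 a methyl group and C9 the hydroxyl.

The target is a cyclooctane with a cis-fused cyclopropane across C4–C6 and a butenolide fused across C2=C3. It has six stereocentres: C1 (R), C4 (R), C6 (R), C7 (S), C9 (S) and C10 (S). On the ring, the C1 side chain, the C9 hydroxyl and the cyclopropane methylene lie on one face and the C7 methyl on the other. C10 is exocyclic, so the ring cannot relay its configuration.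

The sensitive groups are the primary acetate, the butenolide (which makes C1–H and C18–H2 γ-acidic, so C1 can epimerise), the vinylcyclopropane conjugated to the lactone, and the electron-rich C14=C15 alkene, which competes in any electrophilic reaction on a ring alkene. The hard parts are the medium ring, the 1,4-relation between C1 and C7, and the link between the ring and C10.

The strategy rests on one feature. If C9 and C4 are both raised to ketones, C1 is the central carbon of a cyclic 1,3-diketone. C18–C2=C3–C19 then has the oxidation pattern of a 4-oxybut-2-ynoate inserted between C1 and C4.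

## Retrosynthetic reasoning

Cyclopropane. The C4–C5 and C5–C6 bonds of 26 are cut last, giving cis-alkene 24 and a methylene unit. In 24 the C9 hydroxyl sits on the face that must receive C5 and the C7 methyl blocks the other face. Placing this step last also means the acid-sensitive vinylcyclopropane is never carried through other chemistry.

C9 carbinol. The C9–H bond of 24 is traced back to ketone 23. The acetate is already in place in 23, so the two hydroxyls of the target never have to be told apart. The forward reduction must deliver hydride anti to the C1 side chain.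

Acetate and lactone. 23 comes from primary alcohol 22. The lactone O–C19 bond, the C9 carbonyl and the free C11 hydroxyl of 22 are all unmasked in one acidic operation from 20, which carries a methyl ester, two silyl ethers and a C9 ketal. The lactone is closed late because a butenolide would be deprotonated at C18 in the enolisation that follows in the backward direction.

C4=C6 alkene. The alkene of 20 is traced through enol triflate 19 to the C4 ketone of 17. Enolisation must go toward C6, which requires that C9 is not a ketone at that point (otherwise C1–H is by far the most acidic site). Hence the C9 ketal in 17, which comes from enedione 16 by selective ketalisation of the non-conjugated carbonyl.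

Key disconnection. In 16 the bonds C1–C2 and C3–C4 are cut and C1–C4 is rejoined. This returns 2-substituted dione 12 and ynoate 14. The cut is made here because it uses the natural polarity of both partners and accounts for every carbon of the ring and the lactone. The forward step must add C1 to C2, close C3 onto C4 and then cleave C1–C4.

C11 oxidation level. 12 comes from alcohol 10, 10 from aldehyde 9 and 9 from nitro compound 7. The nitro group is the carbanion-stabilising group that lets C11 arrive as a one-carbon unit.

C1–C10 bond. 7 is cut at C1–C10 into nitroalkene 5 and dione 6. An enantioselective conjugate addition sets C10, the only stereocentre that nothing else in the molecule can control.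

Simple precursors. 5 comes from aldehyde 1 and nitromethane 2 through nitro alcohol 3. 14 comes from hydroxy ynoate 13.

## Alternatives that were turned down

Alternative 1: The ring is cut at C2–C3 and C7–C8, leading back to ester A2, in which a sorbate is tethered through O–C18 to a 2-silyloxydiene. In the forward direction Ni(cod)2 with PPh3 (zerovalent nickel) would join the two dienes in an intramolecular [4+4] cycloaddition to give A1, closing the eight-membered ring and the lactone together.
- For it: two C–C bonds and two rings form in one step, and the C4=C6 alkene needed for the cyclopropane is delivered in place. On that point it is stronger than the chosen route, which must convert a ketone into this alkene over three steps.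
- Against it: the ester tether must adopt its disfavoured s-cis conformation. A2 also holds an electron-rich silyloxydiene next to an electron-poor dienoate, so an intramolecular [4+2] reaction is the likely competitor. C7 forms at a substituted diene terminus with only the remote C10 centre to bias it. The lactone of A1 is saturated, so C2 and C3 stereocentres are created and then destroyed by a dehydrogenation whose regiochemistry (toward C2 or toward C4) is not secured.
- Comparison: the chosen strategy gives the butenolide oxidation level directly, from cheaper pieces and a precedented anionic cascade.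

Alternative 2: The ring is cut at C8–C9, leading back to iodo aldehyde A4. CrCl2 with catalytic NiCl2 (a Nozaki–Hiyama–Kishi reaction) would add the (Z)-alkenyl iodide to the aldehyde to give A3, the C7=C8 dehydro target. A hydroxyl-directed hydrogenation would then set C7.
- For it: the reaction tolerates lactone and acetate and forms the ring and the carbinol together. The cyclopropane could be made early on a simple allylic alcohol with reliable reagent control, which is stronger than the late, remotely directed cyclopropanation used here.
- Against it: A4 has C1 both α to the aldehyde and γ to the butenolide, so it would enolise and epimerise readily. Closure to a (Z)-cyclooctenol has no built-in control at C9. The final hydrogenation must reduce a trisubstituted alkene conjugated to a cyclopropane without touching C14=C15 and without opening the three-membered ring. Most of the steps are spent before the key step.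
- Comparison: the chosen strategy places its risk early, on inexpensive material.

Alternative 3: The C1–C2 bond is cut, leading back to twelve-membered allylic lactone A6. Its silyl ketene acetal would undergo a ring-contracting Ireland–Claisen rearrangement to acid A5, forming C1–C2 and breaking C11–O.
- For it: the [3,3] shift is stereospecific and sets C1 kinetically, whereas the chosen route relies on thermodynamic control at C1. On that point the alternative is stronger.
- Against it: A5 carries the carboxyl on C2 and a masked ketone on C3, the reverse of the butenolide pattern. The acid would have to be reduced to C18H2OH and a carbonyl carbon added at C3, and the C2 stereocentre is made only to be lost. The C10=C11 methylene must then be turned into the C10 stereocentre with exocyclic diastereocontrol. A6 already needs the cyclopropane, C7 and C9 in place.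
- Comparison: this is the longest route, and the chosen strategy reaches the full carbon skeleton in eight steps.

Key step: step 8

## Remarks on the chemistry

- In step 3, whichever catalyst enantiomer gives the (S)-adduct is used.
- 16 is drawn as the enedione. It may equilibrate with enol tautomers, which are assumed to converge on 17.
- C1 is configurationally labile until step 14. Its configuration as drawn is assumed to be the thermodynamic one.

## Route

Step 1
Reactants: 1 5-methylhex-4-enal; 2 nitromethane
Product: 3 6-methyl-1-nitrohept-5-en-2-ol (racemic)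
Conditions: Et3N (0.2 equiv), MeNO2 (5 equiv), THF, 0 °C to rt
Reagents that add atoms: none
Why: Henry reaction; the nitronate of 2 adds to the aldehyde, and the mild base and excess nitromethane suppress self-aldol of 1.

Step 2
Reactants: 3 6-methyl-1-nitrohept-5-en-2-ol
Product: 5 (E)-6-methyl-1-nitrohepta-1,5-diene, via nitro mesylate 4 (not isolated)
Conditions: MsCl (1.2 equiv), Et3N (2.5 equiv), CH2Cl2, 0 °C
Reagents that add atoms: none
Why: Mesylation followed by E1cB elimination through the nitronate should give the conjugated (E)-nitroalkene.

Step 3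
Reactants: 5 (E)-6-methyl-1-nitrohepta-1,5-diene; 6 5-methylcyclohexane-1,3-dione
Product: 7 5-methyl-2-[(2S)-6-methyl-1-nitrohept-5-en-2-yl]cyclohexane-1,3-dione (largely enolised)
Conditions: 1-[3,5-bis(trifluoromethyl)phenyl]-3-[trans-2-(dimethylamino)cyclohexyl]thiourea (10 mol%, the enantiomer that delivers the (S)-adduct), 6 (1.2 equiv), CH2Cl2, −20 °C
Reagents that add atoms: none
Why: Organocatalytic Michael addition; the thiourea binds the nitro group and the amine delivers the dione enolate to one enantiotopic face of C10, which sets C10 (S) under catalyst control.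

Step 4
Reactants: 7 5-methyl-2-[(2S)-6-methyl-1-nitrohept-5-en-2-yl]cyclohexane-1,3-dione
Product: 9 (2S)-6-methyl-2-(4-methyl-2,6-dioxocyclohexyl)hept-5-enal, present mainly as its bicyclic lactol, via disodium nitronate enolate 8 (not isolated)
Conditions: NaOMe (2.2 equiv), MeOH, 0 °C; then TiCl3 (aq, 4 equiv), NH4OAc buffer (pH 5–6), rt; crude product used at once
Reagents that add atoms: water, O
Why: Reductive Nef reaction; trivalent titanium reduces the nitronate to the imine, which hydrolyses in the buffer. The near-neutral medium should spare the trisubstituted alkene, and the lactol form shields C10 from epimerisation.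

Step 5
Reactants: 9 (2S)-6-methyl-2-(4-methyl-2,6-dioxocyclohexyl)hept-5-enal
Product: 10 2-[(2S)-1-hydroxy-6-methylhept-5-en-2-yl]-5-methylcyclohexane-1,3-dione
Conditions: NaBH4 (2 equiv), EtOH, 0 °C; then aq. citric acid to pH 5
Reagents that add atoms: none
Why: Borohydride reduction of the aldehyde released from the lactol; the dione is present as its enolate and is not reduced.

Step 6
Reactants: 10 2-[(2S)-1-hydroxy-6-methylhept-5-en-2-yl]-5-methylcyclohexane-1,3-dione
Product: 12 2-[(2S)-1-(tert-butyldimethylsilyloxy)-6-methylhept-5-en-2-yl]-5-methylcyclohexane-1,3-dione, via bis-silyl compound 11 (not isolated)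
Conditions: TBSCl (2.2 equiv), imidazole, DMF, rt; then K2CO3 (cat.), MeOH/H2O, 0 °C
Reagents that add atoms: tert-butyldimethylsilyl chloride, CC(C)(C)[Si](C)(C)Cl
Why: Silylation of the primary alcohol and the enol, then selective cleavage of the labile vinylogous silyl ester by mild base, which leaves the alkyl silyl ether.

Step 7
Reactants: 13 methyl 4-hydroxybut-2-ynoate
Product: 14 methyl 4-(tert-butyldimethylsilyloxy)but-2-ynoate
Conditions: TBSCl (1.1 equiv), imidazole, CH2Cl2, 0 °C
Reagents that add atoms: tert-butyldimethylsilyl chloride, CC(C)(C)[Si](C)(C)Cl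
Why: Standard silylation of a primary propargylic alcohol; it prevents oxa-Michael oligomerisation of the ynoate in step 8.

Step 8
Reactants: 12 2-[(2S)-1-(tert-butyldimethylsilyloxy)-6-methylhept-5-en-2-yl]-5-methylcyclohexane-1,3-dione; 14 methyl 4-(tert-butyldimethylsilyloxy)but-2-ynoate
Product: 16 methyl (3R,6S)-2-[(tert-butyldimethylsilyloxy)methyl]-3-[(2S)-1-(tert-butyldimethylsilyloxy)-6-methylhept-5-en-2-yl]-6-methyl-4,8-dioxocyclooct-1-ene-1-carboxylate (C1 R, C7 S, C10 S in the target numbering), via fused cyclobutenol adduct 15 (not isolated)
Conditions: Cs2CO3 (0.2 equiv), 14 (1.2 equiv), DMSO, 25–40 °C; chromatographic separation from the C7 epimer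
Reagents that add atoms: none
Why: The caesium enolate of 12 adds through C1 to the β-carbon C2 of 14 (Michael addition), leaving a vinyl anion at C3. C1 is now quaternary and carries no proton to quench it, so C3 attacks the neighbouring ring carbonyl C4 in a 4-exo-trig aldol closure to give cyclobutenol alkoxide 15. Retro-aldol cleavage of C1–C4 then releases the strain, so the eight-membered ring arises by fragmentation of the bicyclo[4.2.0] system and not by direct closure; the C1 carbanion leaves as an enolate stabilised by C9=O and, vinylogously, by the keto ester, and is protonated by fresh 12, which turns the base over. The closest known reaction type is the base-mediated two-carbon ring expansion of cyclic 1,3-dicarbonyl compounds with acetylenic esters (formal alkyne insertion into a C–C bond). The cis geometry of C2=C3, which places C18 and C19 on the same side for lactonisation, is enforced because C1 and C4 are joined in the cyclobutene before cleavage. The step needs C- over O-attack of the enolate and regioselective bonding of C1 to C2; the first rests on the soft caesium enolate in DMSO and the second on the polarity of the ynoate. C1 is set by thermodynamic protonation and stays labile until step 14. C7 arises from the choice between the two diastereotopic ring carbonyls, for which only the remote C10 centre offers a bias; both C7 epimers are therefore expected, and 16 is separated from its C7 epimer here or, if C1 lability blurs the separation, at the stage of 17.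

Step 9
Reactants: 16 enedione (as named in step 8)
Product: 17 C9 ethylene ketal (1,3-dioxolane) of 16, configuration unchanged
Conditions: 1,2-bis(trimethylsilyloxy)ethane (3 equiv), TMSOTf (0.05 equiv), CH2Cl2, −78 to −20 °C; pyridine quench
Reagents that add atoms: 1,2-bis(trimethylsilyloxy)ethane, C[Si](C)(C)OCCO[Si](C)(C)C
Why: Silyl-triflate-catalysed ketalisation is kinetically selective for saturated ketones; the C4 carbonyl is conjugated and part of a keto ester and should remain. With C9 masked, C1–H is no longer the most acidic site.

Step 10
Reactants: 17 C9 ethylene ketal of 16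
Product: 19 C4 enol triflate of 17 (C4=C6 cis in the ring, conjugated with C2=C3), via lithium enolate 18 (not isolated)
Conditions: LiN(iPr)2 (LDA, 1.15 equiv), THF, −78 °C; then PhNTf2 (1.2 equiv), −78 to 0 °C
Reagents that add atoms: N-phenylbis(trifluoromethanesulfonimide), O=S(=O)(N(c1ccccc1)S(=O)(=O)C(F)(F)F)C(F)(F)F
Why: Kinetic deprotonation of an enone by a hindered lithium amide occurs at the α′ position (C6) to give the cross-conjugated enolate, which is O-sulfonylated. The γ positions are slower: C1 is tertiary and flanked by the ketal, and C18 bears oxygen.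

Step 11
Reactants: 19 C4 enol triflate of 17
Product: 20 diene ester (triflate of 19 replaced by hydrogen; C2=C3 and cis C4=C6, C9 ketal, both silyl ethers)
Conditions: Pd(OAc)2 (5 mol%), PPh3 (10 mol%), HCO2H (2 equiv), Et3N (3 equiv), DMF, 60 °C
Reagents that add atoms: none
Why: Palladium-catalysed formate reduction of an enol triflate (oxidative addition, decarboxylation of formate to a palladium hydride, reductive elimination) with retention of alkene geometry.

Step 12
Reactants: 20 diene ester
Product: 22 (4R,7S)-4-[(2S)-1-hydroxy-6-methylhept-5-en-2-yl]-7-methyl-6,7-dihydro-3H-cycloocta[c]furan-1,5(4H)-dione (butenolide, C9 ketone, free C11 hydroxyl), via dihydroxy keto ester 21 (not isolated)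
Conditions: 1 M HCl (aq)/THF 1:3, 25 °C
Reagents that add atoms: water, O
Why: Aqueous acid hydrolyses the ketal and both silyl ethers; the C18 hydroxyl, held cis to the ester across C2=C3, lactonises spontaneously. C1 equilibrates under these conditions.

Step 13
Reactants: 22 keto butenolide alcohol
Product: 23 (2S)-6-methyl-2-[(4R,7S)-7-methyl-1,5-dioxo-1,3,4,5,6,7-hexahydrocycloocta[c]furan-4-yl]hept-5-en-1-yl acetate
Conditions: Ac2O (1.5 equiv), pyridine, CH2Cl2, 0 °C
Reagents that add atoms: acetic anhydride, CC(=O)OC(C)=O
Why: Acylation of the only hydroxyl present; doing it before the C9 reduction removes any need to distinguish two hydroxyls later.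

Step 14
Reactants: 23 keto butenolide acetate
Product: 24 (2S)-2-[(4R,5S,7S)-5-hydroxy-7-methyl-1-oxo-1,3,4,5,6,7-hexahydrocycloocta[c]furan-4-yl]-6-methylhept-5-en-1-yl acetate
Conditions: Li[HB(sBu)3] (L-Selectride, 1.2 equiv), THF, −78 °C; H2O quench
Reagents that add atoms: none
Why: The bulky hydride should attack the C9 carbonyl from the face opposite the C1 side chain, giving the cis C1/C9 relation (C9 S). At −78 °C the ketone reacts far faster than the lactone or the acetate.

Step 15
Reactants: 24 hydroxy butenolide acetate
Product: 26 target CNP0267808.2, (1R,4R,6R,7S,9S,10S) in the numbering used here, via ethylzinc alkoxide 25 (not isolated)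
Conditions: Et2Zn (2.2 equiv), CH2I2 (2.2 equiv), CH2Cl2, −20 to 0 °C; aq. NH4Cl
Reagents that add atoms: diiodomethane, ICI
Why: Simmons–Smith cyclopropanation (diethylzinc variant); the zinc alkoxide at C9 should hold the carbenoid on the hydroxyl face, which is also the face anti to the C7 methyl. Addition to the cis alkene is stereospecific, so C4 and C6 form as the cis-fused cyclopropane.

## Compound list

1 | 5-methylhex-4-enal | CC(C)=CCCC=O | starting material
2 | nitromethane | C[N+](=O)[O-] | starting material
3 | 6-methyl-1-nitrohept-5-en-2-ol (racemic) | CC(C)=CCCC(O)C[N+](=O)[O-] | intermediate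
4 | 6-methyl-1-nitrohept-5-en-2-yl methanesulfonate | CC(C)=CCCC(OS(C)(=O)=O)C[N+](=O)[O-] | intermediate
5 | (E)-6-methyl-1-nitrohepta-1,5-diene | CC(C)=CCC/C=C/[N+](=O)[O-] | intermediate
6 | 5-methylcyclohexane-1,3-dione | CC1CC(=O)CC(=O)C1 | starting material
7 | 5-methyl-2-[(2S)-6-methyl-1-nitrohept-5-en-2-yl]cyclohexane-1,3-dione | O=C1CC(C)CC(=O)C1[C@H](CCC=C(C)C)C[N+](=O)[O-] | intermediate
8 | disodium salt of 7 (dione enolate and nitronate) | [Na+].[Na+].[O-]C1=C([C@H](CCC=C(C)C)C=[N+]([O-])[O-])C(=O)CC(C)C1 | intermediate
9 | (2S)-6-methyl-2-(4-methyl-2,6-dioxocyclohexyl)hept-5-enal (open form of the lactol) | O=C1CC(C)CC(=O)C1[C@H](CCC=C(C)C)C=O | intermediate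
10 | 2-[(2S)-1-hydroxy-6-methylhept-5-en-2-yl]-5-methylcyclohexane-1,3-dione | O=C1CC(C)CC(=O)C1[C@H](CCC=C(C)C)CO | intermediate
11 | 3-(tert-butyldimethylsilyloxy)-2-[(2S)-1-(tert-butyldimethylsilyloxy)-6-methylhept-5-en-2-yl]-5-methylcyclohex-2-en-1-one | CC(C)(C)[Si](C)(C)OC1=C([C@H](CCC=C(C)C)CO[Si](C)(C)C(C)(C)C)C(=O)CC(C)C1 | intermediate
12 | 2-[(2S)-1-(tert-butyldimethylsilyloxy)-6-methylhept-5-en-2-yl]-5-methylcyclohexane-1,3-dione | O=C1CC(C)CC(=O)C1[C@H](CCC=C(C)C)CO[Si](C)(C)C(C)(C)C | intermediate
13 | methyl 4-hydroxybut-2-ynoate | COC(=O)C#CCO | starting material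
14 | methyl 4-(tert-butyldimethylsilyloxy)but-2-ynoate | COC(=O)C#CCO[Si](C)(C)C(C)(C)C | intermediate
15 | methyl 8-[(tert-butyldimethylsilyloxy)methyl]-1-[(2S)-1-(tert-butyldimethylsilyloxy)-6-methylhept-5-en-2-yl]-6-hydroxy-4-methyl-2-oxobicyclo[4.2.0]oct-7-ene-7-carboxylate (formed as its caesium alkoxide, diastereomer mixture) | COC(=O)C1=C(CO[Si](C)(C)C(C)(C)C)C2([C@H](CCC=C(C)C)CO[Si](C)(C)C(C)(C)C)C(=O)CC(C)CC12O | intermediate
16 | methyl (3R,6S)-2-[(tert-butyldimethylsilyloxy)methyl]-3-[(2S)-1-(tert-butyldimethylsilyloxy)-6-methylhept-5-en-2-yl]-6-methyl-4,8-dioxocyclooct-1-ene-1-carboxylate | COC(=O)/C1=C(\CO[Si](C)(C)C(C)(C)C)[C@@H]([C@H](CCC=C(C)C)CO[Si](C)(C)C(C)(C)C)C(=O)C[C@H](C)CC1=O | intermediate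
17 | C9 ethylene ketal (1,3-dioxolane) of 16 | COC(=O)/C1=C(\CO[Si](C)(C)C(C)(C)C)[C@@H]([C@H](CCC=C(C)C)CO[Si](C)(C)C(C)(C)C)C2(OCCO2)C[C@H](C)CC1=O | intermediate
18 | lithium C4 enolate of 17 (C4=C6) | CC(C)(C)[Si](C)(C)OC[C@@H](CCC=C(C)C)[C@@H]1/C(CO[Si](C)(C)C(C)(C)C)=C(C(=O)OC)\C([O-])=C/[C@@H](C)CC12OCCO2.[Li+] | intermediate
19 | C4 enol triflate of 17 (cis C4=C6) | CC(C)(C)[Si](C)(C)OC[C@@H](CCC=C(C)C)[C@@H]1/C(CO[Si](C)(C)C(C)(C)C)=C(C(=O)OC)\C(OS(=O)(=O)C(F)(F)F)=C/[C@@H](C)CC12OCCO2 | intermediate
20 | diene ester (C2=C3 and cis C4=C6, C9 ketal, C11 and C18 silyl ethers) | CC(C)(C)[Si](C)(C)OC[C@@H](CCC=C(C)C)[C@@H]1/C(CO[Si](C)(C)C(C)(C)C)=C(C(=O)OC)\C=C/[C@@H](C)CC12OCCO2 | intermediate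
21 | dihydroxy keto ester (C9 ketone, C11 and C18 hydroxyls, methyl ester) | OC[C@@H](CCC=C(C)C)[C@@H]1/C(CO)=C(C(=O)OC)\C=C/[C@@H](C)CC1=O | intermediate
22 | (4R,7S)-4-[(2S)-1-hydroxy-6-methylhept-5-en-2-yl]-7-methyl-6,7-dihydro-3H-cycloocta[c]furan-1,5(4H)-dione | OC[C@@H](CCC=C(C)C)[C@@H]1C2=C(C(=O)OC2)/C=C\[C@@H](C)CC1=O | intermediate
23 | (2S)-6-methyl-2-[(4R,7S)-7-methyl-1,5-dioxo-1,3,4,5,6,7-hexahydrocycloocta[c]furan-4-yl]hept-5-en-1-yl acetate | CC(=O)OC[C@@H](CCC=C(C)C)[C@@H]1C2=C(C(=O)OC2)/C=C\[C@@H](C)CC1=O | intermediate
24 | (2S)-2-[(4R,5S,7S)-5-hydroxy-7-methyl-1-oxo-1,3,4,5,6,7-hexahydrocycloocta[c]furan-4-yl]-6-methylhept-5-en-1-yl acetate | CC(=O)OC[C@@H](CCC=C(C)C)[C@@H]1C2=C(C(=O)OC2)/C=C\[C@@H](C)C[C@@H]1O | intermediate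
25 | ethylzinc alkoxide of 24 | CC(=O)OC[C@@H](CCC=C(C)C)[C@@H]1C2=C(C(=O)OC2)/C=C\[C@@H](C)C[C@@H]1O[Zn]CC | intermediate
26 | CNP0267808.2, (1R,4R,6R,7S,9S,10S) in the numbering used here | CC(=O)OC[C@@H](CCC=C(C)C)[C@@H]1C2=C(C(=O)OC2)[C@@H]2C[C@@H]2[C@@H](C)C[C@@H]1O | target

## Step count and least certain steps

Total: 15 steps. Longest linear sequence: 14 steps (steps 1–6 and 8–15); step 7 is a one-step side branch.

Step 8 (key step). Three things can go wrong, all linked to the congestion around C1:
- O-alkenylation of the enolate may compete with C-attack.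
- The vinyl anion may be protonated by unreacted 12 before it cyclises; running the step with a full equivalent of base would remove that proton source.
- The two ring carbonyls are expected to be attacked without useful discrimination, so about half of the material ends up as the C7 epimer.

Fallback: setting out from 12, the dione is converted with TMSCl and Et3N into its trimethylsilyl enol ether F1. A [2+2] cycloaddition of F1 with 14, catalysed by bis(trifluoromethanesulfonyl)imide or promoted by EtAlCl2 in CH2Cl2 at −78 °C (a Mukaiyama–Michael addition followed by ring closure), gives the silyloxy cyclobutene F2. Methanolysis of the tertiary silyl ether with K2CO3 in MeOH triggers the same retro-aldol opening and returns to the route at 16. This variant blocks the enol oxygen and has no proton source; the C7 epimers still have to be separated.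

Step 9. The C9 carbonyl is an α-branched medium-ring ketone and may ketalise sluggishly; forcing conditions risk loss of a silyl ether or migration of the double bond. Fallback: setting out from 16, C9 is masked by reduction instead. NaBH4 in MeOH/CH2Cl2 at −78 °C (saturated ketone before conjugated ketone) gives the C9 alcohol F3, and Et3SiOTf with 2,6-lutidine gives its triethylsilyl ether F4. The sequence of steps 10 and 11 then gives the enol triflate F5 and the diene F6. 1 M HCl in THF removes all three silyl groups and closes the lactone to give the diol F7. Selective acetylation of the primary hydroxyl with AcCl and 2,4,6-collidine at −78 °C returns to the route at 24.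

Step 10. Deprotonation at a γ position (C1 or C18) instead of C6 would give a regioisomeric dienyl triflate. Fallback: setting out from 17, Luche reduction (NaBH4, CeCl3·7H2O, MeOH, −78 °C) gives the C4 allylic alcohol F8. Syn-dehydration with methyl N-(triethylammoniosulfonyl)carbamate inner salt in toluene at 60 °C can take a hydrogen only from C6 and returns to the route at 20.

Step 15. The carbenoid may react with the electron-rich C14=C15 alkene (loss of chemoselectivity). Direction by a hydroxyl three carbons away across a medium ring may also be weak, which would give slow reaction or the wrong face. Fallback: setting out from 24, palladium-catalysed cyclopropanation with diazomethane (Pd(OAc)2, 5 mol%, Et2O, 0 °C) is used. It is selective for the disubstituted conjugated alkene over the trisubstituted one and relies on approach anti to the C7 methyl. It arrives directly at 26 and passes through no new compound (F0).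

Step 14. Facial selectivity at C9 may be poor, since the C7 methyl lies on the face the hydride must use, and C1 may equilibrate toward the wrong epimer under the basic hydride. Fallback: setting out from 23, a catalyst-controlled Corey–Bakshi–Shibata reduction (B-methyl oxazaborolidine, catecholborane, toluene, −78 °C) is used under non-basic conditions, with the catalyst enantiomer chosen for the (S)-carbinol. It arrives at 24 and passes through no new compound (F0).

Step 4. Dehydration of the lactol to a furan would destroy C10, and epimerisation of C10 could occur through the open aldehyde. Formation of the dianion may also be incomplete. Fallback: setting out from 7, the nitro group is reduced under neutral conditions with SnCl2·2H2O, PhSH and Et3N in MeCN to the aldoxime F9. Transoximation with aqueous glyoxylic acid returns to the route at 9, which is reduced at once as in step 5.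

## Further compounds

F1 | step 8 | 2-[(2S)-1-(tert-butyldimethylsilyloxy)-6-methylhept-5-en-2-yl]-5-methyl-3-(trimethylsilyloxy)cyclohex-2-en-1-one | C[Si](C)(C)OC1=C([C@H](CCC=C(C)C)CO[Si](C)(C)C(C)(C)C)C(=O)CC(C)C1
F2 | step 8 | methyl 8-[(tert-butyldimethylsilyloxy)methyl]-1-[(2S)-1-(tert-butyldimethylsilyloxy)-6-methylhept-5-en-2-yl]-4-methyl-2-oxo-6-(trimethylsilyloxy)bicyclo[4.2.0]oct-7-ene-7-carboxylate | COC(=O)C1=C(CO[Si](C)(C)C(C)(C)C)C2([C@H](CCC=C(C)C)CO[Si](C)(C)C(C)(C)C)C(=O)CC(C)CC12O[Si](C)(C)C
F3 | step 9 | C9 alcohol from 16 (C9 S, C4 ketone retained) | COC(=O)/C1=C(\CO[Si](C)(C)C(C)(C)C)[C@@H]([C@H](CCC=C(C)C)CO[Si](C)(C)C(C)(C)C)[C@@H](O)C[C@H](C)CC1=O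
F4 | step 9 | C9 triethylsilyl ether of F3 | COC(=O)/C1=C(\CO[Si](C)(C)C(C)(C)C)[C@@H]([C@H](CCC=C(C)C)CO[Si](C)(C)C(C)(C)C)[C@@H](O[Si](CC)(CC)CC)C[C@H](C)CC1=O
F5 | step 9 | C4 enol triflate of F4 (cis C4=C6) | CC(C)(C)[Si](C)(C)OC[C@@H](CCC=C(C)C)[C@@H]1/C(CO[Si](C)(C)C(C)(C)C)=C(C(=O)OC)\C(OS(=O)(=O)C(F)(F)F)=C/[C@@H](C)C[C@@H]1O[Si](CC)(CC)CC
F6 | step 9 | diene ester with C9 triethylsilyl ether | CC(C)(C)[Si](C)(C)OC[C@@H](CCC=C(C)C)[C@@H]1/C(CO[Si](C)(C)C(C)(C)C)=C(C(=O)OC)\C=C/[C@@H](C)C[C@@H]1O[Si](CC)(CC)CC
F7 | step 9 | diol butenolide (24 without the acetyl group) | OC[C@@H](CCC=C(C)C)[C@@H]1C2=C(C(=O)OC2)/C=C\[C@@H](C)C[C@@H]1O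
F8 | step 10 | C4 allylic alcohol from 17 (either C4 epimer) | COC(=O)/C1=C(\CO[Si](C)(C)C(C)(C)C)[C@@H]([C@H](CCC=C(C)C)CO[Si](C)(C)C(C)(C)C)C2(OCCO2)C[C@H](C)CC1O
F9 | step 4 | (2S)-6-methyl-2-(4-methyl-2,6-dioxocyclohexyl)hept-5-enal oxime | O=C1CC(C)CC(=O)C1[C@H](CCC=C(C)C)C=NO
F0 | step 15 | none | none
F0 | step 14 | none | none
A1 | alternative 1 | cis-fused cycloocta-1,5-diene lactone with C9 silyl enol ether | CC(C)(C)[Si](C)(C)OC[C@@H](CCC=C(C)C)C1=C(O[Si](C)(C)C(C)(C)C)C[C@H](C)/C=C\[C@@H]2C(=O)OC[C@H]12
A2 | alternative 1 | sorbate ester of the 2-silyloxydienyl alcohol (tethered bis-diene) | C/C=C/C=C/C(=O)OC/C=C(\[C@H](CCC=C(C)C)CO[Si](C)(C)C(C)(C)C)C(=C)O[Si](C)(C)C(C)(C)C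
A3 | alternative 2 | C7=C8 dehydro target (cyclic allylic alcohol) | CC(=O)OC[C@@H](CCC=C(C)C)[C@@H]1C2=C(C(=O)OC2)[C@@H]2C[C@@H]2/C(C)=C\[C@@H]1O
A4 | alternative 2 | (Z)-alkenyl iodide aldehyde (seco precursor) | CC(=O)OC[C@@H](CCC=C(C)C)[C@@H](C=O)C1=C(C(=O)OC1)[C@@H]1C[C@@H]1/C(C)=C\I
A5 | alternative 3 | eight-membered carbocyclic acid with C10=C11 methylene | C=C(CCC=C(C)C)[C@@H]1[C@@H](C(=O)O)C2(OCCO2)[C@@H]2C[C@@H]2[C@@H](C)C[C@@H]1O[Si](C)(C)C(C)(C)C
A6 | alternative 3 | twelve-membered allylic lactone | O=C1CC2(OCCO2)[C@@H]2C[C@@H]2[C@@H](C)C[C@H](O[Si](C)(C)C(C)(C)C)/C=C(\CCC=C(C)C)CO1
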